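**Plan**

- Enabling feature: ring A (the 2,4-dihydroxybenzoate) carries the ester carbonyl carbon on C1 and the benzylic carbon C1' of the 8-acetoxyundecyl chain on the neighbouring C6, with an oxygen on C2 beside C1. Both ring bonds (C6–C1' and C1–C=O) are cut together, back to 3,5-bis(benzyloxy)benzyne and the C1'–C(=O) σ-bond of an α-phenylsulfonyl ester that already holds the chain and the ester alcohol.
- Further cuts: C1'–C2' (alkylation of a sulfonylacetate), the sulfonylacetate C(=O)–O bond, the aryl–CH2 bond of the distal ring (B-alkyl Suzuki), the C6–C7 bond of each undecyl chain (epoxide opening), and the O–SO3 bond.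
- Forward order: two copper-catalysed Grignard openings of (S)-2-propyloxirane give both chains; the distal ring is attached; the alcohol is esterified with (phenylsulfonyl)acetic acid and alkylated with the acetoxy chain; the aryne then inserts, setting up the substitution pattern of ring A and the hindered benzoate in one operation.
- End game: SmI2 removes the sulfonyl helper, the MOM ether is cleaved, the freed phenol is sulfated, and hydrogenolysis removes three benzyl ethers.
- Stereochemistry: both (S) carbinol centres come from (S)-2-propyloxirane, opened at its CH2; their C–O bonds are never broken afterwards, and the acyl transfer in the key step proceeds with retention.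

Key step: step 11

Remark: the target is drawn as the free aryl hydrogen sulfate; the sulfate is carried as its sodium salt (26) and the acid form is liberated in the last operation. Compounds 16 and 23 are mixtures of epimers at the sulfonyl-bearing carbon, which becomes CH2 in step 12.

**Route**

Step 1
Reactants: 1 5-bromobenzene-1,3-diol
Product: 2 3-(benzyloxy)-5-bromophenol
Conditions: BnBr (1.0 equiv), K2CO3, acetone, reflux
Reagents that add atoms: benzyl bromide, BrCc1ccccc1
Why: Williamson etherification of one of two equivalent phenols with one equivalent of benzyl bromide should give the mono-ether statistically, separable from diol and bis-ether, which differentiates the two oxygens of the distal ring at the outset.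

Step 2
Reactants: 2 3-(benzyloxy)-5-bromophenol
Product: 3 1-(benzyloxy)-3-bromo-5-(methoxymethoxy)benzene
Conditions: NaH, MOMCl, DMF, 0 °C
Reagents that add atoms: chloromethyl methyl ether, COCCl
Why: O-alkylation of the sodium phenoxide (Williamson-type) masks the phenol destined for sulfation as a MOM ether that should withstand organometallics, base, fluoride and SmI2 and be cleavable beside benzyl ethers.

Step 3
Reactants: 5 6-bromohex-1-ene; 4 (S)-2-propyloxirane
Product: 7 (S)-undec-10-en-4-ol, via hex-5-enylmagnesium bromide 6 (not isolated)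
Conditions: Mg, THF, rt; then 4, CuI (10 mol %), −30 → 0 °C; H2O
Reagents that add atoms: none
Why: Copper-catalysed Grignard opening of the terminal epoxide at its unsubstituted carbon (SN2) should give the secondary alcohol; the stereocentre of 4 takes no part in bond breaking, so its (S) configuration is carried over.

Step 4
Reactants: 7 (S)-undec-10-en-4-ol; 3 1-(benzyloxy)-3-bromo-5-(methoxymethoxy)benzene
Product: 9 (S)-11-[3-(benzyloxy)-5-(methoxymethoxy)phenyl]undecan-4-ol, via the O,B-bis(9-BBN) adduct 8 (not isolated)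
Conditions: 9-BBN (2.2 equiv), THF, 0 °C → rt; then 3, PdCl2(dppf) (5 mol %), aq K3PO4, DMF, 60 °C
Reagents that add atoms: none
Why: B-alkyl Suzuki–Miyaura coupling, in which anti-Markovnikov hydroboration of the terminal alkene (a second equivalent of borane is taken up by the hydroxyl as a borinate, hydrolysed on work-up) and Pd-catalysed sp3–sp2 coupling with the aryl bromide should join chain and distal ring without touching the benzyl and MOM ethers.

Step 5
Reactants: 9 (S)-11-[3-(benzyloxy)-5-(methoxymethoxy)phenyl]undecan-4-ol; 10 2-(phenylsulfonyl)acetic acid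
Product: 11 (S)-11-[3-(benzyloxy)-5-(methoxymethoxy)phenyl]undecan-4-yl 2-(phenylsulfonyl)acetate
Conditions: DCC, DMAP (cat.), CH2Cl2, 0 °C → rt
Reagents that add atoms: none
Why: Steglich esterification of an unhindered acetic acid with the secondary alcohol should be easy and occurs at the O–H bond (retention at carbon); it lays down the future benzoate C(=O)–O bond before the arene is present.

Step 6
Reactants: 12 1-bromo-5-chloropentane; 4 (S)-2-propyloxirane
Product: 14 (S)-10-chlorodecan-4-ol, via (5-chloropentyl)magnesium bromide 13 (not isolated)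
Conditions: Mg, THF, rt; then 4, CuI (10 mol %), −30 → 0 °C; H2O
Reagents that add atoms: none
Why: The Grignard reagent forms selectively at the C–Br bond, and copper-catalysed SN2 opening of the epoxide at CH2 should give the ω-chloro alcohol with the (S) centre of 4 unchanged.

Step 7
Reactants: 14 (S)-10-chlorodecan-4-ol
Product: 15 (S)-10-chlorodecan-4-yl acetate
Conditions: Ac2O, pyridine, DMAP (cat.), CH2Cl2, rt
Reagents that add atoms: acetic anhydride, CC(=O)OC(C)=O
Why: DMAP-catalysed acetylation installs the acetate of the target directly on the (S) alcohol, with retention at carbon.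

Step 8
Reactants: 11 (S)-11-[3-(benzyloxy)-5-(methoxymethoxy)phenyl]undecan-4-yl 2-(phenylsulfonyl)acetate; 15 (S)-10-chlorodecan-4-yl acetate
Product: 16 (S)-11-[3-(benzyloxy)-5-(methoxymethoxy)phenyl]undecan-4-yl (9S)-9-acetoxy-2-(phenylsulfonyl)dodecanoate (C2 epimers)
Conditions: Cs2CO3, NaI (0.2 equiv), DMF, 50 °C
Reagents that add atoms: none
Why: SN2 C-alkylation of the doubly stabilised sulfonylacetate carbanion with the primary chloride (Finkelstein activation in situ) should stop at mono-alkylation because of α-branching; the new α-centre forms as an epimer mixture and is erased in step 12.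

Step 9
Reactants: 17 3,5-bis(benzyloxy)phenol
Product: 18 3,5-bis(benzyloxy)-2-bromophenol
Conditions: NBS (1.0 equiv), CH2Cl2, −78 °C
Reagents that add atoms: N-bromosuccinimide, O=C1CCC(=O)N1Br
Why: Electrophilic aromatic bromination should occur ortho to the free hydroxyl, positions 2 and 6 being equivalent and less hindered than C4 between the two benzyloxy groups.

Step 10
Reactants: 18 3,5-bis(benzyloxy)-2-bromophenol
Product: 21 3,5-bis(benzyloxy)-2-(trimethylsilyl)phenyl trifluoromethanesulfonate, via aryl trimethylsilyl ether 19 (not isolated), via lithium 2-silylphenoxide 20 (not isolated)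
Conditions: HMDS, THF, 65 °C, evaporation; n-BuLi, THF, −100 °C; Tf2O, −100 °C → rt
Reagents that add atoms: hexamethyldisilazane, C[Si](C)(C)N[Si](C)(C)C; trifluoromethanesulfonic anhydride, O=S(=O)(OS(=O)(=O)C(F)(F)F)C(F)(F)F
Why: O-silylation, bromine–lithium exchange with 1,3-O→C silyl migration (retro-Brook rearrangement) and O-triflation of the resulting phenoxide is the standard one-pot entry to ortho-silylaryl triflates (Kobayashi aryne precursors).

Step 11
Reactants: 16 (S)-11-[3-(benzyloxy)-5-(methoxymethoxy)phenyl]undecan-4-yl (9S)-9-acetoxy-2-(phenylsulfonyl)dodecanoate; 21 3,5-bis(benzyloxy)-2-(trimethylsilyl)phenyl trifluoromethanesulfonate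
Product: 23 (S)-11-[3-(benzyloxy)-5-(methoxymethoxy)phenyl]undecan-4-yl 2-[(8S)-8-acetoxy-1-(phenylsulfonyl)undecyl]-4,6-bis(benzyloxy)benzoate (C1' epimers), via 3,5-bis(benzyloxy)benzyne 22 (not isolated)
Conditions: 21 (1.3 equiv), CsF (3 equiv), MeCN–THF, 60 °C
Reagents that add atoms: none
Why: Proposed new method: fluoride releases the aryne 22 from 21 and deprotonates the α-C–H of 16 (flanked by PhSO2 and CO2R); the tertiary carbanion adds to the aryne carbon distal to the C3 benzyloxy group, the aryl anion so formed attacks the ester carbonyl, and the resulting benzocyclobutenoxide fragments by C–C cleavage to a sulfonyl-stabilised benzylic anion that is protonated, so the aryne is inserted into the C(α)–C(=O) bond and the ring–C1' bond and the ring–carboxyl bond form together without any esterification at the hindered carbonyl. The closest known reaction types are the aryne acyl-alkylation of β-keto esters, the alkoxycarbonyl-transferring aryne insertion into malonate C–C bonds and the aryne insertion into β-keto sulfones; what has not been shown is the combination of a sulfonyl-stabilised α-alkyl carbanion with transfer of an ester carbonyl. No ring is kept, the only closure being the transient four-membered benzocyclobutenoxide (4-exo-trig attack of the aryl anion on the ester C=O), which opens again in the same operation. The sulfonyl-bearing benzylic carbon forms without control as an epimer mixture, which is harmless because step 12 turns it into CH2, and the two carbinol centres are untouched because the acyl group migrates with its O–C bond intact. The step needs attack at the correct aryne carbon, secured by the inductive effect and aryne distortion caused by the C3 benzyloxy group (the C5 benzyloxy group is remote from both aryne carbons), and it needs acyl transfer to outrun proton capture by the aryl anion, which the four-centre intramolecular geometry and the aprotic medium favour. Only one transferable acyl group sits on the carbanion carbon, the remote acetate is out of reach, and the sulfonyl sulfur is a poorer electrophile than the ester carbon.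

Step 12
Reactants: 23 (S)-11-[3-(benzyloxy)-5-(methoxymethoxy)phenyl]undecan-4-yl 2-[(8S)-8-acetoxy-1-(phenylsulfonyl)undecyl]-4,6-bis(benzyloxy)benzoate
Product: 24 (S)-11-[3-(benzyloxy)-5-(methoxymethoxy)phenyl]undecan-4-yl 2-[(S)-8-acetoxyundecyl]-4,6-bis(benzyloxy)benzoate
Conditions: SmI2 (4 equiv), HMPA, MeOH, THF, −78 → −20 °C
Reagents that add atoms: none
Why: Reductive desulfonylation by single-electron transfer, in which the benzylic C–S bond fragments to benzenesulfinate and a benzylic radical that is reduced and protonated, should leave esters, acetate, benzyl and MOM ethers untouched and erase the epimeric centre.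

Step 13
Reactants: 24 (S)-11-[3-(benzyloxy)-5-(methoxymethoxy)phenyl]undecan-4-yl 2-[(S)-8-acetoxyundecyl]-4,6-bis(benzyloxy)benzoate
Product: 25 (S)-11-[3-(benzyloxy)-5-hydroxyphenyl]undecan-4-yl 2-[(S)-8-acetoxyundecyl]-4,6-bis(benzyloxy)benzoate
Conditions: ZnBr2, n-PrSH, CH2Cl2, 0 °C
Reagents that add atoms: none
Why: Lewis acid-assisted thiolysis of the methoxymethyl acetal should free the single phenol within minutes without cleaving the aryl benzyl ethers, the acetate or the benzoate.

Step 14
Reactants: 25 (S)-11-[3-(benzyloxy)-5-hydroxyphenyl]undecan-4-yl 2-[(S)-8-acetoxyundecyl]-4,6-bis(benzyloxy)benzoate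
Product: 26 sodium 3-(benzyloxy)-5-[(S)-8-({2-[(S)-8-acetoxyundecyl]-4,6-bis(benzyloxy)benzoyl}oxy)undecyl]phenyl sulfate
Conditions: SO3·pyridine (5 equiv), pyridine, 40 °C; then aq NaHCO3
Reagents that add atoms: sulfur trioxide–pyridine complex, O=S(=O)=O.c1ccncc1; sodium hydrogen carbonate, [Na+].OC(=O)[O-]
Why: O-sulfonation of the only free hydroxyl with the SO3·pyridine complex should give the aryl sulfate monoester, isolated as its sodium salt after bicarbonate work-up.

Step 15
Reactants: 26 sodium 3-(benzyloxy)-5-[(S)-8-({2-[(S)-8-acetoxyundecyl]-4,6-bis(benzyloxy)benzoyl}oxy)undecyl]phenyl sulfate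
Product: 27 Integracin D
Conditions: H2 (1 atm), 10 % Pd/C, MeOH/EtOAc, rt; then 0.1 M HCl (1.0 equiv), 0 °C, extraction
Reagents that add atoms: none
Why: Palladium-catalysed hydrogenolysis should remove the three aryl benzyl ethers without affecting the acetate, the benzoate or the aryl sulfate, and one equivalent of cold dilute acid converts the sodium salt into the hydrogen sulfate as drawn.

**Compound list**

1 | 5-bromobenzene-1,3-diol (5-bromoresorcinol) | Oc1cc(O)cc(Br)c1 | starting material
2 | 3-(benzyloxy)-5-bromophenol | Oc1cc(Br)cc(OCc2ccccc2)c1 | intermediate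
3 | 1-(benzyloxy)-3-bromo-5-(methoxymethoxy)benzene | COCOc1cc(Br)cc(OCc2ccccc2)c1 | intermediate
4 | (S)-2-propyloxirane [(S)-1,2-epoxypentane] | CCC[C@H]1CO1 | starting material
5 | 6-bromohex-1-ene | C=CCCCCBr | starting material
6 | hex-5-enylmagnesium bromide | C=CCCCC[Mg]Br | intermediate (not isolated)
7 | (S)-undec-10-en-4-ol | CCC[C@@H](CCCCCC=C)O | intermediate
8 | O,B-bis(9-BBN) adduct of 7 (B-alkyl borane, hydroxyl as borinate) | CCC[C@@H](CCCCCCCB1C2CCCC1CCC2)OB1C2CCCC1CCC2 | intermediate (not isolated)
9 | (S)-11-[3-(benzyloxy)-5-(methoxymethoxy)phenyl]undecan-4-ol | CCC[C@@H](CCCCCCCc1cc(OCc2ccccc2)cc(OCOC)c1)O | intermediate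
10 | 2-(phenylsulfonyl)acetic acid | OC(=O)CS(=O)(=O)c1ccccc1 | starting material
11 | (S)-11-[3-(benzyloxy)-5-(methoxymethoxy)phenyl]undecan-4-yl 2-(phenylsulfonyl)acetate | O=C(CS(=O)(=O)c1ccccc1)O[C@@H](CCC)CCCCCCCc1cc(OCc2ccccc2)cc(OCOC)c1 | intermediate
12 | 1-bromo-5-chloropentane | ClCCCCCBr | starting material
13 | (5-chloropentyl)magnesium bromide | ClCCCCC[Mg]Br | intermediate (not isolated)
14 | (S)-10-chlorodecan-4-ol | CCC[C@@H](CCCCCCCl)O | intermediate
15 | (S)-10-chlorodecan-4-yl acetate | CCC[C@@H](CCCCCCCl)OC(C)=O | intermediate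
16 | (S)-11-[3-(benzyloxy)-5-(methoxymethoxy)phenyl]undecan-4-yl (9S)-9-acetoxy-2-(phenylsulfonyl)dodecanoate (C2 epimers) | CCC[C@@H](CCCCCCC(C(=O)O[C@@H](CCC)CCCCCCCc1cc(OCc2ccccc2)cc(OCOC)c1)S(=O)(=O)c1ccccc1)OC(C)=O | intermediate
17 | 3,5-bis(benzyloxy)phenol | Oc1cc(OCc2ccccc2)cc(OCc2ccccc2)c1 | starting material
18 | 3,5-bis(benzyloxy)-2-bromophenol | Oc1cc(OCc2ccccc2)cc(OCc2ccccc2)c1Br | intermediate
19 | [3,5-bis(benzyloxy)-2-bromophenoxy]trimethylsilane | C[Si](C)(C)Oc1cc(OCc2ccccc2)cc(OCc2ccccc2)c1Br | intermediate (not isolated)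
20 | lithium 3,5-bis(benzyloxy)-2-(trimethylsilyl)phenoxide | [Li+].[O-]c1cc(OCc2ccccc2)cc(OCc2ccccc2)c1[Si](C)(C)C | intermediate (not isolated)
21 | 3,5-bis(benzyloxy)-2-(trimethylsilyl)phenyl trifluoromethanesulfonate | C[Si](C)(C)c1c(OS(=O)(=O)C(F)(F)F)cc(OCc2ccccc2)cc1OCc1ccccc1 | intermediate
22 | 3,5-bis(benzyloxy)benzyne | C1#CC(OCc2ccccc2)=CC(OCc2ccccc2)=C1 | intermediate (not isolated)
23 | (S)-11-[3-(benzyloxy)-5-(methoxymethoxy)phenyl]undecan-4-yl 2-[(8S)-8-acetoxy-1-(phenylsulfonyl)undecyl]-4,6-bis(benzyloxy)benzoate (C1' epimers) | CCC[C@@H](CCCCCCC(c1cc(OCc2ccccc2)cc(OCc2ccccc2)c1C(=O)O[C@@H](CCC)CCCCCCCc1cc(OCc2ccccc2)cc(OCOC)c1)S(=O)(=O)c1ccccc1)OC(C)=O | intermediate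
24 | (S)-11-[3-(benzyloxy)-5-(methoxymethoxy)phenyl]undecan-4-yl 2-[(S)-8-acetoxyundecyl]-4,6-bis(benzyloxy)benzoate | CCC[C@@H](CCCCCCCc1cc(OCc2ccccc2)cc(OCc2ccccc2)c1C(=O)O[C@@H](CCC)CCCCCCCc1cc(OCc2ccccc2)cc(OCOC)c1)OC(C)=O | intermediate
25 | (S)-11-[3-(benzyloxy)-5-hydroxyphenyl]undecan-4-yl 2-[(S)-8-acetoxyundecyl]-4,6-bis(benzyloxy)benzoate | CCC[C@@H](CCCCCCCc1cc(OCc2ccccc2)cc(OCc2ccccc2)c1C(=O)O[C@@H](CCC)CCCCCCCc1cc(OCc2ccccc2)cc(O)c1)OC(C)=O | intermediate
26 | sodium 3-(benzyloxy)-5-[(S)-8-({2-[(S)-8-acetoxyundecyl]-4,6-bis(benzyloxy)benzoyl}oxy)undecyl]phenyl sulfate | CCC[C@@H](CCCCCCCc1cc(OCc2ccccc2)cc(OCc2ccccc2)c1C(=O)O[C@@H](CCC)CCCCCCCc1cc(OCc2ccccc2)cc(OS(=O)(=O)[O-])c1)OC(C)=O.[Na+] | intermediate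
27 | Integracin D | CCC[C@@H](CCCCCCCc1cc(O)cc(O)c1C(=O)O[C@@H](CCC)CCCCCCCc1cc(O)cc(OS(=O)(=O)O)c1)OC(C)=O | target

**Step count**

Total steps: 15. Longest linear sequence: 10 steps (1, 2, 4, 5, 8, 11, 12, 13, 14, 15).

**Steps most likely to fail**

Step 11. The aryl anion formed after carbanion addition may be protonated before it reaches the ester carbonyl, giving plain α-arylation instead of insertion. The carbanion may also attack the wrong aryne carbon, or the product anion may be arylated a second time. The fallback uses only known chemistry, sets out from 1, 7 and 9 and comes back at 24, so that steps 5 to 12 and the sulfonyl helper are not needed. Compound 1 is benzylated twice (BnBr, K2CO3, DMF) to 1,3-bis(benzyloxy)-5-bromobenzene F1. This is formylated (POCl3, DMF, Vilsmeier–Haack) to 2,4-bis(benzyloxy)-6-bromobenzaldehyde F2 and oxidised (NaClO2, NaH2PO4, 2-methylbut-2-ene, Pinnick) to 2,4-bis(benzyloxy)-6-bromobenzoic acid F3. Oxalyl chloride with catalytic DMF converts the acid into 2,4-bis(benzyloxy)-6-bromobenzoyl chloride F4, which acylates the sodium alkoxide of 9 (NaHMDS, THF) to (S)-11-[3-(benzyloxy)-5-(methoxymethoxy)phenyl]undecan-4-yl 2,4-bis(benzyloxy)-6-bromobenzoate F5. In parallel 7 is acetylated (Ac2O, pyridine, DMAP) to (S)-undec-10-en-4-yl acetate F6 and hydroborated with 9-BBN to the B-alkyl-9-BBN borane of F6 F7. B-alkyl Suzuki–Miyaura coupling of F7 with F5 (PdCl2(dppf), K3PO4, THF/DMF/H2O, 60 °C) should then form the same aryl–CH2 bond and give 24.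

Step 9. Bromination may take place para to the hydroxyl (between the two benzyloxy groups) or twice, which would place silicon and triflate wrongly in the aryne precursor. The fallback replaces electrophilic substitution by directed ortho-metalation; it sets out from 17 and comes back at 21. Compound 17 is carbamoylated (isopropyl isocyanate, Et3N cat., CH2Cl2) to 3,5-bis(benzyloxy)phenyl N-isopropylcarbamate F8. After N-silylation in situ (TBSOTf, TMEDA) this is lithiated between the carbamate and the neighbouring benzyloxy group (n-BuLi, TMEDA, −78 °C) and quenched with TMSCl to give 3,5-bis(benzyloxy)-2-(trimethylsilyl)phenyl N-isopropylcarbamate F9. The carbamate is removed (Et2NH, DBU, MeCN, 40 °C) to give 3,5-bis(benzyloxy)-2-(trimethylsilyl)phenol F10, which is triflated (PhNTf2, Cs2CO3) to 21.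

Step 4. The borane may be consumed unproductively by the free hydroxyl, or the electron-rich aryl bromide may couple slowly, leaving protodeboronation and β-hydride elimination to dominate. The fallback reverses the polarity and the order of bond formation; it sets out from 3 and comes back at 9. Compound 3 is converted with magnesium (THF) into [3-(benzyloxy)-5-(methoxymethoxy)phenyl]magnesium bromide F11. Copper-catalysed coupling with an excess of 1,6-dibromohexane (Li2CuCl4 cat., THF, 0 °C) should give 1-(benzyloxy)-3-(6-bromohexyl)-5-(methoxymethoxy)benzene F12. Its Grignard reagent, {6-[3-(benzyloxy)-5-(methoxymethoxy)phenyl]hexyl}magnesium bromide F13, opens epoxide 4 (CuI cat., THF, −30 → 0 °C) at the CH2 to give 9 with the (S) centre unchanged.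

**Further compounds**

F1 | step 11 | 1,3-bis(benzyloxy)-5-bromobenzene | Brc1cc(OCc2ccccc2)cc(OCc2ccccc2)c1
F2 | step 11 | 2,4-bis(benzyloxy)-6-bromobenzaldehyde | O=Cc1c(Br)cc(OCc2ccccc2)cc1OCc1ccccc1
F3 | step 11 | 2,4-bis(benzyloxy)-6-bromobenzoic acid | OC(=O)c1c(Br)cc(OCc2ccccc2)cc1OCc1ccccc1
F4 | step 11 | 2,4-bis(benzyloxy)-6-bromobenzoyl chloride | ClC(=O)c1c(Br)cc(OCc2ccccc2)cc1OCc1ccccc1
F5 | step 11 | (S)-11-[3-(benzyloxy)-5-(methoxymethoxy)phenyl]undecan-4-yl 2,4-bis(benzyloxy)-6-bromobenzoate | CCC[C@@H](CCCCCCCc1cc(OCc2ccccc2)cc(OCOC)c1)OC(=O)c1c(Br)cc(OCc2ccccc2)cc1OCc1ccccc1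
F6 | step 11 | (S)-undec-10-en-4-yl acetate | CCC[C@@H](CCCCCC=C)OC(C)=O
F7 | step 11 | B-alkyl-9-BBN borane of F6 [(S)-11-(9-borabicyclo[3.3.1]nonan-9-yl)undecan-4-yl acetate] | CCC[C@@H](CCCCCCCB1C2CCCC1CCC2)OC(C)=O
F8 | step 9 | 3,5-bis(benzyloxy)phenyl N-isopropylcarbamate | CC(C)NC(=O)Oc1cc(OCc2ccccc2)cc(OCc2ccccc2)c1
F9 | step 9 | 3,5-bis(benzyloxy)-2-(trimethylsilyl)phenyl N-isopropylcarbamate | CC(C)NC(=O)Oc1cc(OCc2ccccc2)cc(OCc2ccccc2)c1[Si](C)(C)C
F10 | step 9 | 3,5-bis(benzyloxy)-2-(trimethylsilyl)phenol | Oc1cc(OCc2ccccc2)cc(OCc2ccccc2)c1[Si](C)(C)C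
F11 | step 4 | [3-(benzyloxy)-5-(methoxymethoxy)phenyl]magnesium bromide | Br[Mg]c1cc(OCc2ccccc2)cc(OCOC)c1
F12 | step 4 | 1-(benzyloxy)-3-(6-bromohexyl)-5-(methoxymethoxy)benzene | BrCCCCCCc1cc(OCc2ccccc2)cc(OCOC)c1
F13 | step 4 | {6-[3-(benzyloxy)-5-(methoxymethoxy)phenyl]hexyl}magnesium bromide | Br[Mg]CCCCCCc1cc(OCc2ccccc2)cc(OCOC)c1
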